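**Remark 1.** Labdane numbering is used for all bicyclic compounds (ring A = C1–C5 and C10, ring B = C5–C10, C17 on C8, C18 = 4α-methyl, C19 = 4β-CH2O, C20 on C10); the target is read as (3R,4S,5R,6R,10S), i.e. 3α,19-diester, 6β-hydroxyl, 5α-H, 10β-methyl. Ar = 3-(benzyloxy)-6-methoxy-2,4-dimethylphenyl.

**Remark 2.** The key-step precursor and product are used with C3 in the configuration of the target (3R, oxygen axial in ring A). A precursor with (3S) would give the 3-epimer and would need a late inversion at a neopentyl carbinol between two identical silyl ethers.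

## Structural features

The target is a trans-fused decalin with a tetrasubstituted C8=C9 alkene, a methyl group on C8 and an (E)-3-methylpent-2-enoic acid chain on C9. Ring A holds two 1,3-related quaternary carbons, C4 (equatorial methyl C18, axial CH2O C19) and the angular C10 (β-methyl), whose C19 and C20 substituents are syn-diaxial. C3 (axial α-oxygen), C4, C5 (α-H) and C6 (axial β-hydroxyl) are contiguous stereocentres, and C10 is 1,3-related to C4 and C6. The oxygens on C3 and C19 carry isovalerates, while the hindered 6β-hydroxyl and the C15 acid are free, so four oxygen functions must be distinguished. Fragile points are the β,γ-relationship between the C6 oxygen and the C8=C9 alkene (shift into conjugation once C6 is a ketone), the two esters (hydrolysis, acyl shift) and the E-enoate. The real difficulty is setting C10 against C4 with the correct 1,3-relationship and attaching the side chain to C9, which is flanked by C10. The key step exploits the ring-B pattern, oxygen on C9 and C6 and methyl on C8 and C10, which is that of 4-methoxy-2,6-dimethylphenol, so that C10 arises by C-alkylation of that arene at a methyl-bearing ortho carbon by C1 of a tether attached at C5.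

## Logic of the disconnections

**33 to 30.** No skeletal bond is cut. The C15 acid is traced through 32 and 31 to the allylic silyl ether of 30. The gain is that the acid never has to coexist with basic or reducing steps. The demand is an allylic oxidation that leaves the 6β-hydroxyl and the C8=C9 alkene alone.

**30 to 25 and 28.** The C9–C11 bond is cut, an sp2–sp3 bond next to the quaternary C10. This removes the whole side chain as one piece of fixed E-geometry and leaves a ring-B enol triflate. The forward step must couple a primary alkylborane (29) to a hindered tetrasubstituted triflate.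

**25 to 22.** The triflate oxygen on C9 and the hydroxyl on C6 are both traced to the ene-dione of 22. One conjugate hydride addition creates the C8=C9 enolate (via 23, then 24), and one carbonyl reduction sets C6. The demand is hydride delivery to C7 rather than C8, and attack on C6 from the α-face.

**22 to 20.** The two esters are traced to the silyl ethers, and the C6 ketone to the methyl enol ether of 20 (via 21). Acylation is placed where O3 and O19 are the only hydroxyls in the molecule. The demand is that protonation and equilibration at C5 give the trans fusion.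

**20 to 18.** The C1–C10 bond is cut; this is the key disconnection. It opens ring A, removes the quaternary stereocentre C10 and returns ring B to an aromatic phenol. The forward step needs C- rather than O-alkylation, attack at C10 rather than C6, and one face at C10.

**18 to 10.** The C2–C3 bond is cut after the C1 iodide is traced to a terminal alkene (17, 16, 13, 12). This leaves an α-quaternary aldehyde and an allyl nucleophile. The demand is reagent-controlled addition to the Re face to give (3R).

**10 to 7.** The C4–C19 bond is cut as a 1,2-shift (10 from 9, from 8). The quaternary stereocentre C4 is thereby referred to the epoxide of a trisubstituted allylic alcohol. The demand is an enantioselective epoxidation and a stereospecific anti migration.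

**7 to 3 and 5.** The aryl–alkenyl bond C5–C4 is cut (via 6). This gives a simple aryl bromide and a geometrically defined alkenylboronate. The demand is coupling at a di-ortho-substituted bromide with retention of alkene geometry.

**3 to 1, 5 to 4, 28 to 26.** These are functional-group changes only: benzylation and bromination of 1, borylation of 4, silylation and semi-hydrogenation of 26.

## Other disconnections considered

**Alternative 1:** The cut is C5–C10 and C6–C7 together. In the forward sense, heating the (E,E)-nitro-triene A2 gives the trans-fused 6α-nitro decalin A1 by an intramolecular Diels–Alder reaction with the nitro group endo.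
- In its favour: it forms both rings, two C–C bonds and three stereocentres (C5, C6, C10) in one step, which is better than the chosen plan (one ring, one bond, one stereocentre). The C8=C9 alkene and the complete side chain are already in place, so no triflate or hindered coupling at C9 is needed; this too is better.
- Against it: the diene terminus C10 is fully substituted, so one substituent must sit inside the s-cis diene, which slows the cycloaddition and invites 1,5-hydrogen shifts. A2, with a stereodefined tetrasubstituted C9=C10 alkene, is long to make. The nitro group must be turned into the C6 ketone (Nef reaction) before the same late reduction. The acetonide requires the 3β-oxygen, so C3 must later be inverted.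
- Comparison: mechanistically the concerted cycloaddition gives firmer relative control of C5, C6 and C10 than the conformational bias used here (equal or better). Face control by C4 is no firmer than in the chosen plan (equal). In step count it is shorter after the key step and longer before it, so roughly equal overall. The chosen plan keeps the advantage of making C10 from a trivially available arene.

**Alternative 2:** The cut is C4–C5 and C1–C10. In the forward sense, the silyloxydiene ester A5 adds to the methyl-bearing double bond of quinone monoketal A4 (made from 1) under a chiral oxazaborolidinium Lewis acid to give the cis-fused endo adduct A3.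
- In its favour: it is convergent and sets the absolute configuration catalytically from achiral partners, which is better than the two reagent-controlled steps used here. Ring B leaves the step in the same oxidation pattern as 22, so the end-game is equal. C3 arrives at the ketone level, which allows direct reduction to the axial 3α-alcohol (equal or better).
- Against it: the dienophile is an α-methyl enone double bond, a poor partner for a push–pull diene. C4 is only tertiary, so C18 must be added later by alkylation of a β-keto ester with uncertain facial sense. The cis fusion must be corrected at C5.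
- Comparison: it builds two bonds and up to three stereocentres against one and one, and needs fewer steps before the key step. It loses that margin in the quaternisation of C4 and the adjustment of C19. Overall step economy is comparable; certainty of the key reaction is lower.

**Alternative 3:** The cut is C7–C8 and C9–C10. In the forward sense, the ring-A diene A7 adds to methyl but-2-ynoate A8 to give the 1,4-cyclohexadiene A6.
- In its favour: ring B, the C8 methyl, the tetrasubstituted C8=C9 alkene, the quaternary C10 and a C11 carbon on C9 all arrive in one step; delivering the alkene with C11 attached is better than the triflate route.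
- Against it: the bond to C10 must form at a tetrasubstituted diene terminus with the ester-bearing alkyne carbon, which is sterically the worst combination. Face selectivity at C10 again rests on telling C18 from C19 on C4 (equal to the chosen plan, not better). Ring A with C3 and C4 must be made first. The chain must be grown from the C11 ester over several steps. The 3β-silyloxy group again calls for inversion.
- Comparison: two bonds against one, but a longer route before and after the key step and a harsher, less predictable cycloaddition.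

Key step: step 14

## Route

**Step 1**
Reactants: 1 4-methoxy-2,6-dimethylphenol
Product: 2 2-(benzyloxy)-5-methoxy-1,3-dimethylbenzene
Conditions: BnBr, K2CO3, DMF, rt to 50 °C
Reagents that add atoms: benzyl bromide, BrCc1ccccc1
Why: Williamson ether synthesis; the benzyl ether masks the phenol through the organometallic, Lewis-acid and hydride steps and is later removed by hydrogenolysis before the iodide is made.

**Step 2**
Reactants: 2 2-(benzyloxy)-5-methoxy-1,3-dimethylbenzene
Product: 3 2-(benzyloxy)-4-bromo-5-methoxy-1,3-dimethylbenzene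
Conditions: NBS, MeCN, 0 °C to rt
Reagents that add atoms: N-bromosuccinimide, O=C1CCC(=O)N1Br
Why: Electrophilic aromatic bromination; the only free ring positions are the two equivalent ones ortho to methoxy, and the first bromine deactivates the ring toward a second.

**Step 3**
Reactants: 4 ethyl but-2-ynoate
Product: 5 ethyl (2Z)-3-(4,4,5,5-tetramethyl-1,3,2-dioxaborolan-2-yl)but-2-enoate
Conditions: B2pin2, CuCl (3 mol%), Xantphos, NaOt-Bu (cat.), MeOH, THF, rt
Reagents that add atoms: bis(pinacolato)diboron, CC1(C)OB(OC1(C)C)B1OC(C)(C)C(C)(C)O1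
Why: Copper-catalysed β-borylation of an alkynoate; syn addition of boryl-copper followed by protonation by methanol places boron on C3 trans to the ester, which fixes the later aryl/ester trans relationship.

**Step 4**
Reactants: 3 2-(benzyloxy)-4-bromo-5-methoxy-1,3-dimethylbenzene; 5 ethyl (2Z)-3-(pinacolboryl)but-2-enoate
Product: 6 ethyl (2E)-3-Ar-but-2-enoate
Conditions: Pd(OAc)2 (5 mol%), SPhos, K3PO4, toluene/H2O, 90 °C
Reagents that add atoms: none
Why: Suzuki–Miyaura coupling with retention of alkene geometry; the biaryl dialkylphosphine ligand is chosen for the di-ortho-substituted, electron-rich bromide; this forms the C5–C4 bond.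

**Step 5**
Reactants: 6 ethyl (2E)-3-Ar-but-2-enoate
Product: 7 (2E)-3-Ar-but-2-en-1-ol
Conditions: i-Bu2AlH (2.2 equiv), CH2Cl2, −78 °C
Reagents that add atoms: none
Why: 1,2-Reduction of an α,β-unsaturated ester to the allylic alcohol by an aluminium hydride; the alkene geometry is untouched.

**Step 6**
Reactants: 7 (2E)-3-Ar-but-2-en-1-ol
Product: 8 [(2S,3S)-3-Ar-3-methyloxiran-2-yl]methanol
Conditions: t-BuOOH, Ti(Oi-Pr)4 (10 mol%), L-(+)-diethyl tartrate (12 mol%), 4 Å MS, CH2Cl2, −20 °C
Reagents that add atoms: tert-butyl hydroperoxide, CC(C)(C)OO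
Why: Sharpless asymmetric epoxidation; with the L-(+)-tartrate the oxygen is delivered to the face that gives the (2S,3S)-epoxide of an (E)-3,3-disubstituted allylic alcohol, which fixes the absolute configuration later carried to C4.

**Step 7**
Reactants: 8 [(2S,3S)-3-Ar-3-methyloxiran-2-yl]methanol
Product: 9 tert-butyl{[(2S,3S)-3-Ar-3-methyloxiran-2-yl]methoxy}dimethylsilane
Conditions: TBSCl, imidazole, DMF, 0 °C to rt
Reagents that add atoms: tert-butyldimethylsilyl chloride, CC(C)(C)[Si](C)(C)Cl
Why: Silylation of a primary alcohol; the siloxymethyl group is the migrating group of the next step and becomes C19.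

**Step 8**
Reactants: 9 tert-butyl{[(2S,3S)-3-Ar-3-methyloxiran-2-yl]methoxy}dimethylsilane
Product: 10 (2S)-2-Ar-3-[(tert-butyldimethylsilyl)oxy]-2-methylpropanal
Conditions: MeAl(OC6H2-2,6-t-Bu2-4-Br)2 (0.2 equiv), CH2Cl2, −78 °C
Reagents that add atoms: none
Why: Lewis-acid-promoted semipinacol rearrangement of a 2,3-epoxy silyl ether: the bulky aluminium aryloxide opens the epoxide at the tertiary benzylic carbon, the siloxymethyl group migrates anti to the departing oxygen (inversion at that carbon) and the former C2 becomes the aldehyde, so the epoxide configuration is transferred to the all-carbon quaternary centre C4 as (S).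

**Step 9**
Reactants: 10 (2S)-2-Ar-3-[(tert-butyldimethylsilyl)oxy]-2-methylpropanal
Product: 12 (2S,3R)-2-Ar-1-[(tert-butyldimethylsilyl)oxy]-2-methylhex-5-en-3-ol, via borinate 11 (not isolated)
Conditions: (+)-Ipc2B(allyl) [from (−)-α-pinene], Et2O, −78 °C to rt; NaOH, H2O2
Reagents that add atoms: (+)-B-allyldiisopinocampheylborane, C=CCB([C@H]1C[C@H]2C[C@@H]([C@@H]1C)C2(C)C)[C@H]1C[C@H]2C[C@@H]([C@@H]1C)C2(C)C
Why: Asymmetric allylboration through a closed chair transition state forms C2–C3; the borane of the (−)-α-pinene series delivers allyl to the Re face and sets C3 as (R) under reagent control, since the α-quaternary centre has no α-hydrogen and little bias of its own.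

**Step 10**
Reactants: 12 (2S,3R)-2-Ar-1-[(tert-butyldimethylsilyl)oxy]-2-methylhex-5-en-3-ol
Product: 13 (2S,3R)-2-Ar-1,3-bis[(tert-butyldimethylsilyl)oxy]-2-methylhex-5-ene
Conditions: TBSOTf, 2,6-lutidine, CH2Cl2, −78 to 0 °C
Reagents that add atoms: tert-butyldimethylsilyl trifluoromethanesulfonate, CC(C)(C)[Si](C)(C)OS(=O)(=O)C(F)(F)F
Why: Silylation of a hindered secondary alcohol with the silyl triflate; the two bulky silyloxy groups are also the conformational control elements of the key step.

**Step 11**
Reactants: 13 (2S,3R)-2-Ar-1,3-bis[(tert-butyldimethylsilyl)oxy]-2-methylhex-5-ene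
Product: 16 (3R,4S)-4-Ar-3,5-bis[(tert-butyldimethylsilyl)oxy]-4-methylpentan-1-ol, via diol 14 (not isolated), via aldehyde 15 (not isolated)
Conditions: OsO4 (2 mol%), NaIO4, 2,6-lutidine, dioxane/H2O, rt; then NaBH4, MeOH, 0 °C
Reagents that add atoms: sodium periodate (oxygen relayed by OsO4), [Na+].[O-]I(=O)(=O)=O
Why: Lemieux–Johnson oxidative cleavage removes the extra alkene carbon and borohydride reduces the aldehyde to the C1 alcohol; catalytic osmium with periodate spares the electron-rich arene and the benzyl ether.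

**Step 12**
Reactants: 16 (3R,4S)-4-Ar-3,5-bis[(tert-butyldimethylsilyl)oxy]-4-methylpentan-1-ol
Product: 17 (3R,4S)-3,5-bis[(tert-butyldimethylsilyl)oxy]-4-(3-hydroxy-6-methoxy-2,4-dimethylphenyl)-4-methylpentan-1-ol
Conditions: H2 (1 atm), Pd/C, EtOAc, rt
Reagents that add atoms: none
Why: Hydrogenolysis of the aryl benzyl ether; it is done before the iodide is introduced because no alkene or halide is present at this stage.

**Step 13**
Reactants: 17 (3R,4S)-3,5-bis[(tert-butyldimethylsilyl)oxy]-4-(3-hydroxy-6-methoxy-2,4-dimethylphenyl)-4-methylpentan-1-ol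
Product: 18 3-{(2S,3R)-1,3-bis[(tert-butyldimethylsilyl)oxy]-5-iodo-2-methylpentan-2-yl}-4-methoxy-2,6-dimethylphenol
Conditions: I2, PPh3, imidazole, CH2Cl2, 0 °C to rt
Reagents that add atoms: iodine, II
Why: Appel-type iodination; only the primary alcohol is activated by the iodophosphonium species, and the hindered 2,6-dimethylphenol does not react.

**Step 14**
Reactants: 18 3-{(2S,3R)-1,3-bis[(tert-butyldimethylsilyl)oxy]-5-iodo-2-methylpentan-2-yl}-4-methoxy-2,6-dimethylphenol
Product: 20 (3R,4S,10S)-3α,19-bis[(tert-butyldimethylsilyl)oxy]-6-methoxy-11,12,13,14,15,16-hexanorlabda-5,7-dien-9-one, via sodium phenoxide 19 (not isolated)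
Conditions: NaN(SiMe3)2 (1.05 equiv), toluene, 0.01 M, 0 to 80 °C
Reagents that add atoms: none
Why: The base gives the ambident sodium phenoxide, whose ortho carbon C10 displaces the primary iodide at C1 in an intramolecular SN2 step, forming C1–C10 and a 6,6-disubstituted cyclohexa-2,4-dienone that cannot rearomatise because C10 keeps its methyl group. The closest known reaction type is the intramolecular ortho-C-alkylation of phenoxides with dearomatisation to fused cyclohexadienones bearing a quaternary carbon. Ring A closes in the 6-exo-tet mode at C1; O-alkylation would need an eight-membered ring, and high dilution suppresses the intermolecular ether. Attack through the para carbon C6 would also close a six-membered ring, but it would force a C4 substituent to eclipse the C10 methyl in the arene plane, and the tight sodium ion pair in toluene can assist departure of iodide only at the ortho carbon. The new stereocentre C10 is set by C4 and C3 through a chair-like tether: C18 lies in the arene plane beside the small methoxy oxygen, C19 and C3 flank C10 on opposite faces, and the 3-silyloxy and silyloxymethyl groups are anti (both axial), so C1 arrives on the face opposite C19 and the C10 methyl ends syn to C19. The competing chair would put the two bulky silyloxy-bearing groups gauche and press the silyloxymethyl group between the methoxy group and C3; the axial 3-silyloxy group costs little because C4 is fully substituted and C5 is trigonal (one 1,3-diaxial hydrogen only). The step thus needs C- over O-alkylation, C10 over C6 and one face at C10; the first two rest on ring size and ion pairing, while the last rests on a modest conformational bias and is the least secure.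

**Step 15**
Reactants: 20 (3R,4S,10S)-3α,19-bis[(tert-butyldimethylsilyl)oxy]-6-methoxy-11,12,13,14,15,16-hexanorlabda-5,7-dien-9-one
Product: 21 (3R,4S,5S,10S)-3α,19-dihydroxy-11,12,13,14,15,16-hexanorlabd-7-ene-6,9-dione (5α-H)
Conditions: 48% aq. HF, MeCN, 0 °C to rt
Reagents that add atoms: water, O
Why: Acid hydrolysis of the dienol methyl ether (protonation at C5, water at C6) gives the ene-dione, while fluoride removes both silyl ethers; C5 is α to the new C6 ketone and acid-mediated enolisation lets it settle in the trans fusion.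

**Step 16**
Reactants: 21 (3R,4S,5S,10S)-3α,19-dihydroxy-11,12,13,14,15,16-hexanorlabd-7-ene-6,9-dione
Product: 22 (3R,4S,5S,10S)-6,9-dioxo-11,12,13,14,15,16-hexanorlabd-7-ene-3α,19-diyl bis(3-methylbutanoate)
Conditions: (i-PrCH2CO)2O, pyridine, DMAP (cat.), CH2Cl2, 0 °C to rt
Reagents that add atoms: 3-methylbutanoic anhydride, CC(C)CC(=O)OC(=O)CC(C)C
Why: DMAP-catalysed acylation of both hydroxyls at the one stage where O3 and O19 are the only hydroxyls present, so the 6-hydroxyl and C15 oxygen of the target never compete; pyridine is too weak a base to enolise the ene-dione.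

**Step 17**
Reactants: 22 (3R,4S,5S,10S)-6,9-dioxo-11,12,13,14,15,16-hexanorlabd-7-ene-3α,19-diyl bis(3-methylbutanoate)
Product: 24 (3R,4S,5S,10S)-6-oxo-9-{[(trifluoromethyl)sulfonyl]oxy}-11,12,13,14,15,16-hexanorlabd-8-ene-3α,19-diyl bis(3-methylbutanoate), via potassium enolate 23 (not isolated)
Conditions: KBH(s-Bu)3 (1.05 equiv), THF, −78 °C; then N-(5-chloropyridin-2-yl)-N-triflyltriflamide, −78 to 0 °C
Reagents that add atoms: N-(5-chloropyridin-2-yl)bis(trifluoromethanesulfonimide), O=S(=O)(N(c1ccc(Cl)cn1)S(=O)(=O)C(F)(F)F)C(F)(F)F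
Why: Conjugate reduction with enolate trapping (reductive triflation): the bulky borohydride adds to C7, the unsubstituted β-carbon of the C9 enone, because C8 carries a methyl and both carbonyls are too hindered for 1,2-attack; the resulting C8=C9 enolate is O-triflated cold before it can equilibrate.

**Step 18**
Reactants: 24 (3R,4S,5S,10S)-6-oxo-9-{[(trifluoromethyl)sulfonyl]oxy}-11,12,13,14,15,16-hexanorlabd-8-ene-3α,19-diyl bis(3-methylbutanoate)
Product: 25 (3R,4S,5S,6R,10S)-6β-hydroxy-9-{[(trifluoromethyl)sulfonyl]oxy}-11,12,13,14,15,16-hexanorlabd-8-ene-3α,19-diyl bis(3-methylbutanoate)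
Conditions: NaBH4, MeOH/THF, −20 to 0 °C
Reagents that add atoms: none
Why: Borohydride reduction of the C6 ketone; the β-face is blocked by the syn-axial C20 methyl and C19 group, so hydride enters from the α-face and gives the axial 6β-alcohol; esters and the vinyl triflate are inert, and removing the ketone ends the risk of alkene migration.

**Step 19**
Reactants: 26 (2E)-3-methylpent-2-en-4-yn-1-ol
Product: 27 tert-butyldimethyl{[(2E)-3-methylpent-2-en-4-yn-1-yl]oxy}silane
Conditions: TBSCl, imidazole, CH2Cl2, rt
Reagents that add atoms: tert-butyldimethylsilyl chloride, CC(C)(C)[Si](C)(C)Cl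
Why: Silylation of the primary allylic alcohol so that it survives hydroboration and coupling.

**Step 20**
Reactants: 27 tert-butyldimethyl{[(2E)-3-methylpent-2-en-4-yn-1-yl]oxy}silane
Product: 28 tert-butyldimethyl{[(2E)-3-methylpenta-2,4-dien-1-yl]oxy}silane
Conditions: H2 (1 atm), Pd/CaCO3 poisoned with Pb(OAc)2, quinoline, hexane, rt
Reagents that add atoms: none
Why: Semi-hydrogenation of the terminal alkyne of a conjugated enyne over poisoned palladium gives the vinyl group; the trisubstituted E-alkene is not touched.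

**Step 21**
Reactants: 28 tert-butyldimethyl{[(2E)-3-methylpenta-2,4-dien-1-yl]oxy}silane; 25 (3R,4S,5S,6R,10S)-6β-hydroxy-9-triflyloxy-hexanorlabd-8-ene-3α,19-diyl bis(3-methylbutanoate)
Product: 30 (13E)-15-[(tert-butyldimethylsilyl)oxy]-6β-hydroxylabda-8,13-diene-3α,19-diyl bis(3-methylbutanoate), via alkylborane 29 (not isolated)
Conditions: 28, 9-BBN, THF, 0 °C to rt; then 25, Pd(dppf)Cl2 (10 mol%), AsPh3, Cs2CO3, DMF/H2O, rt to 50 °C
Reagents that add atoms: none
Why: 9-BBN hydroborates only the terminal vinyl group, anti-Markovnikov, and the primary alkylborane undergoes B-alkyl Suzuki–Miyaura coupling with the enol triflate to form C9–C11; the hindered 6β-hydroxyl and the esters tolerate the mild aqueous base.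

**Step 22**
Reactants: 30 (13E)-15-[(tert-butyldimethylsilyl)oxy]-6β-hydroxylabda-8,13-diene-3α,19-diyl bis(3-methylbutanoate)
Product: 31 (13E)-6β,15-dihydroxylabda-8,13-diene-3α,19-diyl bis(3-methylbutanoate)
Conditions: HF·pyridine, pyridine, THF, 0 °C
Reagents that add atoms: none
Why: Buffered fluoride cleaves the primary allylic silyl ether without touching the esters.

**Step 23**
Reactants: 31 (13E)-6β,15-dihydroxylabda-8,13-diene-3α,19-diyl bis(3-methylbutanoate)
Product: 32 (13E)-6β-hydroxy-15-oxolabda-8,13-diene-3α,19-diyl bis(3-methylbutanoate)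
Conditions: MnO2, CH2Cl2, rt
Reagents that add atoms: none
Why: MnO2 oxidises only the allylic primary alcohol; the homoallylic, hindered 6β-hydroxyl is left, and the E-enal geometry is kept.

**Step 24**
Reactants: 32 (13E)-6β-hydroxy-15-oxolabda-8,13-diene-3α,19-diyl bis(3-methylbutanoate)
Product: 33 (13E)-6β-hydroxy-3α,19-bis(3-methylbutanoyloxy)labda-8,13-dien-15-oic acid (3R,4S,5R,6R,10S), the target
Conditions: NaClO2, NaH2PO4, 2-methylbut-2-ene, t-BuOH/H2O, rt
Reagents that add atoms: sodium chlorite, [Na+].[O-]Cl=O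
Why: Pinnick oxidation of the enal to the acid; the alkene scavenger removes hypochlorous acid, which protects the C8=C9 alkene, and the secondary alcohol and esters are unaffected.

## Compound list

1 | 4-methoxy-2,6-dimethylphenol | Cc1cc(OC)cc(C)c1O | starting material
2 | 2-(benzyloxy)-5-methoxy-1,3-dimethylbenzene | Cc1cc(OC)cc(C)c1OCc1ccccc1 | intermediate
3 | 2-(benzyloxy)-4-bromo-5-methoxy-1,3-dimethylbenzene | Cc1cc(OC)c(Br)c(C)c1OCc1ccccc1 | intermediate
4 | ethyl but-2-ynoate | CC#CC(=O)OCC | starting material
5 | ethyl (2Z)-3-(4,4,5,5-tetramethyl-1,3,2-dioxaborolan-2-yl)but-2-enoate | C/C(B1OC(C)(C)C(C)(C)O1)=C\C(=O)OCC | intermediate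
6 | ethyl (2E)-3-Ar-but-2-enoate | C/C(=C\C(=O)OCC)c1c(C)c(OCc2ccccc2)c(C)cc1OC | intermediate
7 | (2E)-3-Ar-but-2-en-1-ol | C/C(=C\CO)c1c(C)c(OCc2ccccc2)c(C)cc1OC | intermediate
8 | [(2S,3S)-3-Ar-3-methyloxiran-2-yl]methanol | OC[C@@H]1O[C@@]1(C)c2c(C)c(OCc3ccccc3)c(C)cc2OC | intermediate
9 | tert-butyl{[(2S,3S)-3-Ar-3-methyloxiran-2-yl]methoxy}dimethylsilane | CC(C)(C)[Si](C)(C)OC[C@@H]1O[C@@]1(C)c2c(C)c(OCc3ccccc3)c(C)cc2OC | intermediate
10 | (2S)-2-Ar-3-[(tert-butyldimethylsilyl)oxy]-2-methylpropanal | Cc1cc(OC)c([C@@](C)(CO[Si](C)(C)C(C)(C)C)C=O)c(C)c1OCc1ccccc1 | intermediate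
11 | diisopinocampheylborinate of 12 | Cc1cc(OC)c([C@@](C)(CO[Si](C)(C)C(C)(C)C)[C@H](OB([C@H]2C[C@H]3C[C@@H]([C@@H]2C)C3(C)C)[C@H]2C[C@H]3C[C@@H]([C@@H]2C)C3(C)C)CC=C)c(C)c1OCc1ccccc1 | intermediate (not isolated)
12 | (2S,3R)-2-Ar-1-[(tert-butyldimethylsilyl)oxy]-2-methylhex-5-en-3-ol | Cc1cc(OC)c([C@@](C)(CO[Si](C)(C)C(C)(C)C)[C@H](O)CC=C)c(C)c1OCc1ccccc1 | intermediate
13 | (2S,3R)-2-Ar-1,3-bis[(tert-butyldimethylsilyl)oxy]-2-methylhex-5-ene | Cc1cc(OC)c([C@@](C)(CO[Si](C)(C)C(C)(C)C)[C@H](O[Si](C)(C)C(C)(C)C)CC=C)c(C)c1OCc1ccccc1 | intermediate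
14 | (4R,5S)-5-Ar-4,6-bis[(tert-butyldimethylsilyl)oxy]-5-methylhexane-1,2-diol (both C2 epimers) | Cc1cc(OC)c([C@@](C)(CO[Si](C)(C)C(C)(C)C)[C@H](O[Si](C)(C)C(C)(C)C)CC(O)CO)c(C)c1OCc1ccccc1 | intermediate (not isolated)
15 | (3R,4S)-4-Ar-3,5-bis[(tert-butyldimethylsilyl)oxy]-4-methylpentanal | Cc1cc(OC)c([C@@](C)(CO[Si](C)(C)C(C)(C)C)[C@H](O[Si](C)(C)C(C)(C)C)CC=O)c(C)c1OCc1ccccc1 | intermediate (not isolated)
16 | (3R,4S)-4-Ar-3,5-bis[(tert-butyldimethylsilyl)oxy]-4-methylpentan-1-ol | Cc1cc(OC)c([C@@](C)(CO[Si](C)(C)C(C)(C)C)[C@H](O[Si](C)(C)C(C)(C)C)CCO)c(C)c1OCc1ccccc1 | intermediate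
17 | (3R,4S)-3,5-bis[(tert-butyldimethylsilyl)oxy]-4-(3-hydroxy-6-methoxy-2,4-dimethylphenyl)-4-methylpentan-1-ol | Cc1cc(OC)c([C@@](C)(CO[Si](C)(C)C(C)(C)C)[C@H](O[Si](C)(C)C(C)(C)C)CCO)c(C)c1O | intermediate
18 | 3-{(2S,3R)-1,3-bis[(tert-butyldimethylsilyl)oxy]-5-iodo-2-methylpentan-2-yl}-4-methoxy-2,6-dimethylphenol (key-step precursor) | Cc1cc(OC)c([C@@](C)(CO[Si](C)(C)C(C)(C)C)[C@H](O[Si](C)(C)C(C)(C)C)CCI)c(C)c1O | intermediate
19 | sodium phenoxide of 18 | Cc1cc(OC)c([C@@](C)(CO[Si](C)(C)C(C)(C)C)[C@H](O[Si](C)(C)C(C)(C)C)CCI)c(C)c1[O-].[Na+] | intermediate (not isolated)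
20 | (3R,4S,10S)-3α,19-bis[(tert-butyldimethylsilyl)oxy]-6-methoxy-11,12,13,14,15,16-hexanorlabda-5,7-dien-9-one (key-step product) | CC1=CC(OC)=C2[C@@](C)(CO[Si](C)(C)C(C)(C)C)[C@H](O[Si](C)(C)C(C)(C)C)CC[C@]2(C)C1=O | intermediate
21 | (3R,4S,5S,10S)-3α,19-dihydroxy-11,12,13,14,15,16-hexanorlabd-7-ene-6,9-dione | CC1=CC(=O)[C@H]2[C@@](C)(CO)[C@H](O)CC[C@]2(C)C1=O | intermediate
22 | (3R,4S,5S,10S)-6,9-dioxo-11,12,13,14,15,16-hexanorlabd-7-ene-3α,19-diyl bis(3-methylbutanoate) | CC1=CC(=O)[C@H]2[C@@](C)(COC(=O)CC(C)C)[C@H](OC(=O)CC(C)C)CC[C@]2(C)C1=O | intermediate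
23 | potassium 8-en-9-olate of 22 after hydride addition at C7 | CC1=C([O-])[C@@]2(C)CC[C@@H](OC(=O)CC(C)C)[C@](C)(COC(=O)CC(C)C)[C@@H]2C(=O)C1.[K+] | intermediate (not isolated)
24 | (3R,4S,5S,10S)-6-oxo-9-{[(trifluoromethyl)sulfonyl]oxy}-11,12,13,14,15,16-hexanorlabd-8-ene-3α,19-diyl bis(3-methylbutanoate) | CC1=C(OS(=O)(=O)C(F)(F)F)[C@@]2(C)CC[C@@H](OC(=O)CC(C)C)[C@](C)(COC(=O)CC(C)C)[C@@H]2C(=O)C1 | intermediate
25 | (3R,4S,5S,6R,10S)-6β-hydroxy-9-{[(trifluoromethyl)sulfonyl]oxy}-11,12,13,14,15,16-hexanorlabd-8-ene-3α,19-diyl bis(3-methylbutanoate) | CC1=C(OS(=O)(=O)C(F)(F)F)[C@@]2(C)CC[C@@H](OC(=O)CC(C)C)[C@](C)(COC(=O)CC(C)C)[C@@H]2[C@H](O)C1 | intermediate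
26 | (2E)-3-methylpent-2-en-4-yn-1-ol | C#C/C(C)=C/CO | starting material
27 | tert-butyldimethyl{[(2E)-3-methylpent-2-en-4-yn-1-yl]oxy}silane | C#C/C(C)=C/CO[Si](C)(C)C(C)(C)C | intermediate
28 | tert-butyldimethyl{[(2E)-3-methylpenta-2,4-dien-1-yl]oxy}silane | C=C/C(C)=C/CO[Si](C)(C)C(C)(C)C | intermediate
29 | 9-{(3E)-5-[(tert-butyldimethylsilyl)oxy]-3-methylpent-3-en-1-yl}-9-borabicyclo[3.3.1]nonane | CC(C)(C)[Si](C)(C)OC/C=C(\C)CCB1C2CCCC1CCC2 | intermediate (not isolated)
30 | (13E)-15-[(tert-butyldimethylsilyl)oxy]-6β-hydroxylabda-8,13-diene-3α,19-diyl bis(3-methylbutanoate) | CC1=C(CC/C(C)=C/CO[Si](C)(C)C(C)(C)C)[C@@]2(C)CC[C@@H](OC(=O)CC(C)C)[C@](C)(COC(=O)CC(C)C)[C@@H]2[C@H](O)C1 | intermediate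
31 | (13E)-6β,15-dihydroxylabda-8,13-diene-3α,19-diyl bis(3-methylbutanoate) | CC1=C(CC/C(C)=C/CO)[C@@]2(C)CC[C@@H](OC(=O)CC(C)C)[C@](C)(COC(=O)CC(C)C)[C@@H]2[C@H](O)C1 | intermediate
32 | (13E)-6β-hydroxy-15-oxolabda-8,13-diene-3α,19-diyl bis(3-methylbutanoate) | CC1=C(CC/C(C)=C/C=O)[C@@]2(C)CC[C@@H](OC(=O)CC(C)C)[C@](C)(COC(=O)CC(C)C)[C@@H]2[C@H](O)C1 | intermediate
33 | (13E)-6β-hydroxy-3α,19-bis(3-methylbutanoyloxy)labda-8,13-dien-15-oic acid | CC1=C(CC/C(C)=C/C(=O)O)[C@@]2(C)CC[C@@H](OC(=O)CC(C)C)[C@](C)(COC(=O)CC(C)C)[C@@H]2[C@H](O)C1 | target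

## Step count and least certain steps

Total: 24 steps. Longest linear sequence: 21 steps (steps 1, 2, 4–18 and 21–24).

**Step 14 (key step).** The most likely failure is poor facial selectivity at C10. The chair with the 3-silyloxy group equatorial lies close in energy and leads to the C10 epimer, and no covalent constraint enforces the desired chair. The fallback moves the control element by relaying through the C3 epimer, whose oxygen is equatorial in the chair that gives the correct C10, and correcting C3 afterwards. It sets out from 10 and returns at 20.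
- Allylboration of 10 with the enantiomeric borane, (−)-B-allyldiisopinocampheylborane, gives (2S,3S)-2-Ar-1-[(tert-butyldimethylsilyl)oxy]-2-methylhex-5-en-3-ol F1.
- OsO4/NaIO4 cleavage and NaBH4 reduction give (3S,4S)-4-Ar-5-[(tert-butyldimethylsilyl)oxy]-4-methylpentane-1,3-diol F2.
- Hydrogenolysis gives the corresponding phenol diol F3.
- I2, PPh3 and imidazole convert only the primary hydroxyl, giving the (2S,3S)-iodo alcohol phenol F4.
- NaN(SiMe3)2 (1 equiv) in dilute toluene closes ring A to the 3β-hydroxy dienone F5.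
- Dess–Martin periodinane gives the 3-keto dienone F6.
- LiBH(s-Bu)3 at −78 °C attacks the unconjugated C3 ketone from the equatorial direction and gives the axial 3α-hydroxy dienone F7.
- TBSOTf and 2,6-lutidine then give 20.

**Step 8.** The most likely failure is loss of stereochemical fidelity, or a competing hydride shift, because the tertiary benzylic cation beside the electron-rich arene may outlive the concerted anti migration. The fallback builds C3 and C4 together in one chair transition state. It sets out from 7 and returns at 17.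
- Palladium-catalysed borylation of the allylic alcohol with B2pin2 gives the (E)-allylboronate 2-[(2E)-3-Ar-but-2-en-1-yl]-4,4,5,5-tetramethyl-1,3,2-dioxaborolane F8.
- Addition to 3-(benzyloxy)propanal under a TRIP phosphoric acid (the enantiomer that directs attack to the Si face, expected to be (S)-TRIP) gives (3R,4R)-4-Ar-1-(benzyloxy)-4-methylhex-5-en-3-ol F9; the E-geometry places aryl anti and methyl syn to the hydroxyl.
- OsO4/NaIO4 cleavage of the vinyl group and NaBH4 reduction give (2S,3R)-2-Ar-5-(benzyloxy)-2-methylpentane-1,3-diol F10.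
- TBSOTf gives the bis-silyl ether F11.
- Hydrogenolysis of both benzyl ethers gives 17.

**Step 21.** The most likely failure is slow oxidative addition and transmetallation at the tetrasubstituted triflate beside the quaternary C10, so that protodeboronation of 29 or reduction of the triflate wins. The fallback is a Negishi coupling at the ketone stage, where an alkylzinc reagent tolerates the ketone and esters. It sets out from 28 and 24 and returns at 30.
- Iodinolysis of 29 (I2, NaOMe) gives tert-butyl{[(2E)-5-iodo-3-methylpent-2-en-1-yl]oxy}dimethylsilane F12.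
- Zinc insertion gives the alkylzinc iodide F13.
- Coupling with 24 (Pd(OAc)2, SPhos, THF/DMA) gives the 6-oxo coupled product F14.
- NaBH4 reduction from the α-face gives 30.

## Further compounds

F1 | step 14 | (2S,3S)-2-Ar-1-[(tert-butyldimethylsilyl)oxy]-2-methylhex-5-en-3-ol | Cc1cc(OC)c([C@@](C)(CO[Si](C)(C)C(C)(C)C)[C@@H](O)CC=C)c(C)c1OCc1ccccc1
F2 | step 14 | (3S,4S)-4-Ar-5-[(tert-butyldimethylsilyl)oxy]-4-methylpentane-1,3-diol | Cc1cc(OC)c([C@@](C)(CO[Si](C)(C)C(C)(C)C)[C@@H](O)CCO)c(C)c1OCc1ccccc1
F3 | step 14 | (3S,4S)-5-[(tert-butyldimethylsilyl)oxy]-4-(3-hydroxy-6-methoxy-2,4-dimethylphenyl)-4-methylpentane-1,3-diol | Cc1cc(OC)c([C@@](C)(CO[Si](C)(C)C(C)(C)C)[C@@H](O)CCO)c(C)c1O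
F4 | step 14 | 3-{(2S,3S)-1-[(tert-butyldimethylsilyl)oxy]-3-hydroxy-5-iodo-2-methylpentan-2-yl}-4-methoxy-2,6-dimethylphenol | Cc1cc(OC)c([C@@](C)(CO[Si](C)(C)C(C)(C)C)[C@@H](O)CCI)c(C)c1O
F5 | step 14 | (3S,4S,10S)-19-[(tert-butyldimethylsilyl)oxy]-3β-hydroxy-6-methoxy-11,12,13,14,15,16-hexanorlabda-5,7-dien-9-one | CC1=CC(OC)=C2[C@@](C)(CO[Si](C)(C)C(C)(C)C)[C@@H](O)CC[C@]2(C)C1=O
F6 | step 14 | (4S,10S)-19-[(tert-butyldimethylsilyl)oxy]-6-methoxy-11,12,13,14,15,16-hexanorlabda-5,7-diene-3,9-dione | CC1=CC(OC)=C2[C@@](C)(CO[Si](C)(C)C(C)(C)C)C(=O)CC[C@]2(C)C1=O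
F7 | step 14 | (3R,4S,10S)-19-[(tert-butyldimethylsilyl)oxy]-3α-hydroxy-6-methoxy-11,12,13,14,15,16-hexanorlabda-5,7-dien-9-one | CC1=CC(OC)=C2[C@@](C)(CO[Si](C)(C)C(C)(C)C)[C@H](O)CC[C@]2(C)C1=O
F8 | step 8 | 2-[(2E)-3-Ar-but-2-en-1-yl]-4,4,5,5-tetramethyl-1,3,2-dioxaborolane | C/C(=C\CB1OC(C)(C)C(C)(C)O1)c1c(C)c(OCc2ccccc2)c(C)cc1OC
F9 | step 8 | (3R,4R)-4-Ar-1-(benzyloxy)-4-methylhex-5-en-3-ol | Cc1cc(OC)c([C@@](C)(C=C)[C@H](O)CCOCc2ccccc2)c(C)c1OCc1ccccc1
F10 | step 8 | (2S,3R)-2-Ar-5-(benzyloxy)-2-methylpentane-1,3-diol | Cc1cc(OC)c([C@@](C)(CO)[C@H](O)CCOCc2ccccc2)c(C)c1OCc1ccccc1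
F11 | step 8 | (2S,3R)-2-Ar-5-(benzyloxy)-1,3-bis[(tert-butyldimethylsilyl)oxy]-2-methylpentane | Cc1cc(OC)c([C@@](C)(CO[Si](C)(C)C(C)(C)C)[C@H](O[Si](C)(C)C(C)(C)C)CCOCc2ccccc2)c(C)c1OCc1ccccc1
F12 | step 21 | tert-butyl{[(2E)-5-iodo-3-methylpent-2-en-1-yl]oxy}dimethylsilane | CC(C)(C)[Si](C)(C)OC/C=C(\C)CCI
F13 | step 21 | {(3E)-5-[(tert-butyldimethylsilyl)oxy]-3-methylpent-3-en-1-yl}zinc iodide | CC(C)(C)[Si](C)(C)OC/C=C(\C)CC[Zn]I
F14 | step 21 | (13E)-15-[(tert-butyldimethylsilyl)oxy]-6-oxolabda-8,13-diene-3α,19-diyl bis(3-methylbutanoate) | CC1=C(CC/C(C)=C/CO[Si](C)(C)C(C)(C)C)[C@@]2(C)CC[C@@H](OC(=O)CC(C)C)[C@](C)(COC(=O)CC(C)C)[C@@H]2C(=O)C1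
A1 | alternative 1 | trans-fused 6α-nitro decalin 3β,19-acetonide with the C8=C9 alkene and silylated side chain | CC1=C(CC/C(C)=C/CO[Si](C)(C)C(C)(C)C)[C@@]2(C)CC[C@@H]3OC(C)(C)OC[C@]3(C)[C@@H]2[C@@H]([N+](=O)[O-])C1
A2 | alternative 1 | (E,E)-nitro-triene: C7=C8–C9=C10 diene tethered through C1–C4 (3,19-acetonide) to the C5=C6 nitroalkene | C=C(C)/C(CC/C(C)=C/CO[Si](C)(C)C(C)(C)C)=C(\C)CC[C@@H]1OC(C)(C)OC[C@]1(C)/C=C/[N+](=O)[O-]
A3 | alternative 2 | cis-fused endo adduct (C6 dimethyl ketal, C9 enone, C3 silyl enol ether, C19 methyl ester) | CC1=CC(OC)(OC)[C@@H]2[C@H](C(=O)OC)C(O[Si](C)(C)C(C)(C)C)=CC[C@]2(C)C1=O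
A4 | alternative 2 | 4,4-dimethoxy-2,6-dimethylcyclohexa-2,5-dien-1-one | CC1=CC(OC)(OC)C=C(C)C1=O
A5 | alternative 2 | methyl (2Z)-3-[(tert-butyldimethylsilyl)oxy]penta-2,4-dienoate | COC(=O)/C=C(\O[Si](C)(C)C(C)(C)C)C=C
A6 | alternative 3 | bicyclic 5,8-diene (C6 silyl enol ether, C11 methyl ester on C9, 3β,19-bis-silyl ether) | CC1=C(C(=O)OC)[C@@]2(C)CC[C@H](O[Si](C)(C)C(C)(C)C)[C@](C)(CO[Si](C)(C)C(C)(C)C)C2=C(O[Si](C)(C)C(C)(C)C)C1
A7 | alternative 3 | ring-A diene: 2-methylcyclohex-1-ene bearing a 1-silyloxyvinyl group on C5, with 3β-silyloxy and 4-methyl-4-silyloxymethyl groups | C=C(O[Si](C)(C)C(C)(C)C)C1=C(C)CC[C@H](O[Si](C)(C)C(C)(C)C)[C@]1(C)CO[Si](C)(C)C(C)(C)C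
A8 | alternative 3 | methyl but-2-ynoate | CC#CC(=O)OC
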